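**Assumptions (one line each)**
- The SMILES is natural d‑α‑tocotrienol: (2R) at the chroman carbon, 3′E,7′E side chain.
- The catalyst antipode that delivers (R) in Step 2 cannot be predicted with confidence, so it is fixed by one analytical run (chiral HPLC against natural material after Step 3).

**Retrosynthetic overview**
1. All carbons come from two commercial compounds: 2,3,5‑trimethylhydroquinone (1, C9 arene feedstock) and all‑E geranylgeraniol (2, C20).
2. 2 is raised to the aldehyde level, geranylgeranial (3), so its C1 becomes chroman C4 and its C3 (bearing Me and the C13 chain) becomes chroman C2.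
3. Key disconnection: C4a–C4 and O1–C2 are made in one operation, 1 + 3 → (R)‑chromene 4. The hydroquinone is transiently dearomatised to a vinyl o‑quinone methide, and a chiral Brønsted acid steers its oxa‑6π ring closure, which sets C2.
4. 4 → target 5 by saturating only the aryl‑conjugated C3=C4 bond.
5. Ring order: the benzene ring is bought; the pyran ring is the only ring formed (Step 2).

**Route**

Step 1
Reactants: 2, (2E,6E,10E)‑geranylgeraniol
Product: 3, (2E,6E,10E)‑geranylgeranial
Conditions: activated MnO2 (15 equiv), CH2Cl2, rt, dark; filter through Celite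
Reagents that add atoms: none
Why: Heterogeneous MnO2 allylic oxidation touches only the primary allylic alcohol, stops at the enal and preserves the 2E geometry; the isolated trisubstituted alkenes are inert.

Step 2 (key step)
Reactants: 1, 2,3,5‑trimethylhydroquinone (1.5 equiv); 3, (2E,6E,10E)‑geranylgeranial (1.0 equiv)
Product: 4, (R)‑3,4‑dehydro‑α‑tocotrienol = (R)‑2,5,7,8‑tetramethyl‑2‑[(3E,7E)‑4,8,12‑trimethyltrideca‑3,7,11‑trienyl]‑2H‑chromen‑6‑ol
Conditions: 3,3′‑bis(2,4,6‑triisopropylphenyl)‑BINOL N‑triflylphosphoramide (10 mol %, the antipode that delivers (R)‑4), 5 Å MS, PhMe/CH2Cl2 4:1, −30 → 0 °C, Ar, dark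
Reagents that add atoms: none (both partners are numbered reactants; one H2O is lost; the catalyst contributes no atoms)
Why: Proposed new method: acid‑catalysed Friedel–Crafts hydroxyalkylation at the only free ring position of 1 (ortho to one OH), then loss of water, gives a dearomatised vinyl o‑quinone methide that stays hydrogen‑bonded/ion‑paired to the chiral phosphoramide anion; its disrotatory oxa‑6π closure (equivalently, collapse of the hydroxy‑allyl cation/chiral anion contact pair) re‑aromatises the ring and forms O1–C2 on one face of the prochiral C(Me)(CH2R) terminus, setting (R)‑C2. The closest known reactions are the racemic amine‑ or boronic‑acid‑mediated chromenylation of phenols with citral‑type enals, and the chiral N‑triflylphosphoramide‑catalysed cyclisation of o‑hydroxystyryl allylic alcohols to 2,2‑disubstituted 2H‑chromenes through chiral contact ion pairs.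

Step 3
Reactants: 4, (R)‑3,4‑dehydro‑α‑tocotrienol
Product: 5, (R)‑α‑tocotrienol = (R)‑2,5,7,8‑tetramethyl‑2‑[(3E,7E)‑4,8,12‑trimethyltrideca‑3,7,11‑trienyl]chroman‑6‑ol (target)
Conditions: Na (excess, portionwise), abs. EtOH, reflux, Ar; then aq. NH4Cl, O2‑free work‑up
Reagents that add atoms: none (two H only)
Why: Dissolving‑metal reduction (Na/alcohol, the classical chromenol → chromanol conversion) transfers electrons only into the aryl‑conjugated C3=C4 bond, with protonation at C3 then at benzylic C4; the three isolated trisubstituted alkenes are not reduced and keep their E geometry, and the quaternary C2 is not involved, so (R) is retained.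

**Compound list**
1 | 2,3,5‑trimethylhydroquinone | Cc1cc(O)c(C)c(C)c1O | starting material
2 | (2E,6E,10E)‑geranylgeraniol | CC(C)=CCC/C(C)=C/CC/C(C)=C/CC/C(C)=C/CO | starting material
3 | (2E,6E,10E)‑geranylgeranial | CC(C)=CCC/C(C)=C/CC/C(C)=C/CC/C(C)=C/C=O | intermediate
4 | (R)‑3,4‑dehydro‑α‑tocotrienol (2H‑chromen‑6‑ol) | CC(C)=CCC/C(C)=C/CC/C(C)=C/CC[C@]1(C)C=Cc2c(C)c(O)c(C)c(C)c2O1 | intermediate
5 | (R)‑α‑tocotrienol (2R,3′E,7′E) | CC(C)=CCC/C(C)=C/CC/C(C)=C/CC[C@]1(C)CCc2c(C)c(O)c(C)c(C)c2O1 | target

**Totals**
Total steps: 3. Longest linear sequence: 3 (2 → 3 → 4 → 5).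

**Steps most likely to fail, with fallbacks**
1. Step 2.
   - Risks: slow C–C bond formation at low temperature; weak Me versus CH2R discrimination (low ee); acid‑induced Prins or polyene side reactions of 3.
   - Fallback: make racemic 4 by the achiral thermal condensation of 1 + 3 (PhB(OH)2/AcOH, toluene, Dean–Stark), separate the enantiomers by preparative chiral SFC, and recycle (S)‑4 by UV ring‑opening and thermal re‑closure, which racemises it through the same o‑quinone methide.
2. Step 3.
   - Risks: reductive cleavage of the allylic C2–O aryl ether bond (ring‑opened prenyl‑type hydroquinone); incomplete reduction of the electron‑rich phenoxide.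
   - Fallback: homogeneous hydrogenation with RhCl(PPh3)3/H2 (1 atm, benzene–EtOH, stopped at 1.0 equiv H2). This selects by alkene substitution (cis‑disubstituted C3=C4 versus trisubstituted side‑chain alkenes) instead of by conjugation.
3. Step 1.
   - Risks: partial 2E → 2Z isomerisation or incomplete conversion on scale; supply and purity of all‑E 2.
   - Fallback: build 3 by C–C bond formation: (5E,9E)‑farnesylacetone + diethyl cyanomethylphosphonate (Horner–Wadsworth–Emmons), then DIBAL‑H to the enal, with chromatographic removal of the 2Z isomer.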